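**Retrosynthetic overview**
1. Ring A is bought complete: acetosyringone 1 already carries the C6-OMe/C7-OH/C8-OMe triad and the future C4 carbon. Its two equivalent free ring carbons become C5 and C8a and are pre-oxidised as C–Br in dibromide 2.
2. C–C disconnection (C3–C4): the three-carbon bridge comes from C-acylation of the enolate of 2 with ring B acid chloride 3, giving 1,3-diketone 4.
3. Key C–O disconnections: O1–C8a (closes ring C, giving bromoflavone 5) and C5–OH, both made from 4 in one copper-catalysed operation that ends at target 6.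
4. Ring order: rings A and B are purchased and ring C is formed last. The symmetry of ring A in 4 makes the two C–Br sites equivalent, so no regiochemical question arises.

Assumption: the target is a planar flavone with no stereocentre, so "single enantiomer" requires no stereocontrol; the SMILES is taken as drawn.

**Step 1**
Reactants: 1 acetosyringone, 1-(4-hydroxy-3,5-dimethoxyphenyl)ethan-1-one
Product: 2 1-(2,6-dibromo-4-hydroxy-3,5-dimethoxyphenyl)ethan-1-one
Conditions: NBS (2.2 equiv), MeCN, 0 °C → 40 °C, dark
Reagents that add atoms: N-bromosuccinimide, O=C1CCC(=O)N1Br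
Why: Electrophilic aromatic bromination; the only two ring C–H positions of 1 are equivalent, each is ortho to one methoxy group and para to the other, and NBS in MeCN without acid or light favours ring over side-chain bromination.

**Step 2**
Reactants: 2 1-(2,6-dibromo-4-hydroxy-3,5-dimethoxyphenyl)ethan-1-one; 3 3,4,5-trimethoxybenzoyl chloride
Product: 4 1-(2,6-dibromo-4-hydroxy-3,5-dimethoxyphenyl)-3-(3,4,5-trimethoxyphenyl)propane-1,3-dione
Conditions: LiHMDS (3.2 equiv), THF, −78 °C; then 3 (1.05 equiv), −78 °C → rt; 1 M HCl
Reagents that add atoms: none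
Why: Claisen-type C-acylation of a ketone lithium enolate by an acid chloride; three equivalents of base give the phenoxide/enolate dianion and keep the product as its enolate, and the enolate carbon is far more nucleophilic than the lithium phenoxide buried between two methoxy groups.

**Step 3**
Reactants: 4 1-(2,6-dibromo-4-hydroxy-3,5-dimethoxyphenyl)-3-(3,4,5-trimethoxyphenyl)propane-1,3-dione
Product: 6 5,7-dihydroxy-6,8,3',4',5'-pentamethoxyflavone, via bromoflavone 5 (not isolated)
Conditions: CuI (10 mol%), N,N'-bis(4-hydroxy-2,6-dimethylphenyl)oxalamide (10 mol%), LiOH·H2O (2.1 equiv), degassed DMSO, 80 °C, argon; then LiOH·H2O (3 equiv), H2O (DMSO/H2O 4:1), 100 °C; then 1 M HCl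
Reagents that add atoms: lithium hydroxide (as monohydrate), [Li+].[OH-]
Why: Proposed new method: a one-pot copper-catalysed double Ullmann-type C–O coupling in which the two equivalent C–Br bonds of a 2,6-dibromoaryl 1,3-diketone are used by two different oxygen nucleophiles; with only enough LiOH to form the phenoxide/enolate dianion, the enolate oxygen closes ring C onto either C–Br by oxidative addition at monovalent copper and C–O reductive elimination to give 5, and the hydroxide added afterwards replaces the remaining bromide, which is now coplanar with and peri to the C4 carbonyl so that carbonyl coordination to copper assists the substitution, while the 7-oxido group shields C2 from hydroxide; the closest known reaction types are the copper-catalysed intramolecular O-arylation of 1-(2-bromoaryl)-1,3-diketones to flavones and the copper/oxalamide-catalysed hydroxylation of aryl bromides with hydroxide.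

**Compound list**
1 | acetosyringone, 1-(4-hydroxy-3,5-dimethoxyphenyl)ethan-1-one | CC(=O)c1cc(OC)c(O)c(OC)c1 | starting material
2 | 1-(2,6-dibromo-4-hydroxy-3,5-dimethoxyphenyl)ethan-1-one | CC(=O)c1c(Br)c(OC)c(O)c(OC)c1Br | intermediate
3 | 3,4,5-trimethoxybenzoyl chloride | COc1cc(C(=O)Cl)cc(OC)c1OC | starting material
4 | 1-(2,6-dibromo-4-hydroxy-3,5-dimethoxyphenyl)-3-(3,4,5-trimethoxyphenyl)propane-1,3-dione (mainly enol in solution) | COc1cc(C(=O)CC(=O)c2c(Br)c(OC)c(O)c(OC)c2Br)cc(OC)c1OC | intermediate
5 | 5-bromo-7-hydroxy-6,8-dimethoxy-2-(3,4,5-trimethoxyphenyl)-4H-chromen-4-one | COc1cc(-c2cc(=O)c3c(Br)c(OC)c(O)c(OC)c3o2)cc(OC)c1OC | intermediate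
6 | 5,7-dihydroxy-6,8,3',4',5'-pentamethoxyflavone, 5,7-dihydroxy-6,8-dimethoxy-2-(3,4,5-trimethoxyphenyl)-4H-chromen-4-one | COc1cc(-c2cc(=O)c3c(O)c(OC)c(O)c(OC)c3o2)cc(OC)c1OC | target

**Totals**
Total steps: 3. Longest linear sequence: 3 (1 → 2 → 4 → 6).

**Steps most likely to fail, each with a fallback**

Step 3 (the proposed new step). Risks are protodebromination at C5, hydroxylation before ring closure leaving a monobromide, and binding of copper by the 5-hydroxy-4-keto product. The fallback uses known chemistry only; it sets out from 4 and comes back at 6. Heating 4 with CuI (10 mol%) and K2CO3 in DMF at 100 °C, the known intramolecular Ullmann O-arylation of 2-bromoaryl 1,3-diketones, gives 5, which is isolated. NaOMe and CuBr in DMF/MeOH at 110 °C, the known Ullmann methoxylation of bromoflavones, then give 7-hydroxy-5,6,8-trimethoxy-2-(3,4,5-trimethoxyphenyl)-4H-chromen-4-one F5. BCl3 in CH2Cl2 at 0 °C cleaves only the 5-methyl ether, which chelates boron together with the C4 carbonyl, and gives 6.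

Step 1. Risks are bromination of the acetyl methyl group, stalling at the monobromide, and oxidation of the free phenol. The fallback sets out from 3 and comes back at 6; it builds ring A from phloroglucinol and installs the two methoxy groups last. Adding 3 to the lithium enolate of ethyl acetate (2 equiv, LiHMDS, THF, −78 °C) gives ethyl 3-oxo-3-(3,4,5-trimethoxyphenyl)propanoate F1. Heating this neat with purchased phloroglucinol (benzene-1,3,5-triol) at 240 °C, a thermal pyrone condensation of the Mentzer type, gives 5,7-dihydroxy-2-(3,4,5-trimethoxyphenyl)-4H-chromen-4-one F2. NBS (2.1 equiv) in DMF at 0 °C brominates the two phloroglucinol-type positions and gives 6,8-dibromo-5,7-dihydroxy-2-(3,4,5-trimethoxyphenyl)-4H-chromen-4-one F3. NaOMe and CuBr in DMF/MeOH at 110 °C (Ullmann methoxylation) replace both bromides and give 6.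

Step 2. Risks are O-acylation of the phenoxide and double acylation. The fallback sets out from 2 and comes back at 4; it accepts O-acylation instead of avoiding it. Soft enolisation of 2 with MgBr2·OEt2 (3 equiv) and iPr2NEt (4 equiv) in CH2Cl2 at rt in the presence of 3 (2.2 equiv) acylates both the ketone alpha-carbon and the phenol and gives 3,5-dibromo-2,6-dimethoxy-4-[3-oxo-3-(3,4,5-trimethoxyphenyl)propanoyl]phenyl 3,4,5-trimethoxybenzoate F4. K2CO3 in MeOH at 0 °C → rt then removes only the aryl ester, the diketone being protected as its enolate, and gives 4.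

**Further compounds**
F1 | step 1 | ethyl 3-oxo-3-(3,4,5-trimethoxyphenyl)propanoate | CCOC(=O)CC(=O)c1cc(OC)c(OC)c(OC)c1
F2 | step 1 | 5,7-dihydroxy-2-(3,4,5-trimethoxyphenyl)-4H-chromen-4-one | COc1cc(-c2cc(=O)c3c(O)cc(O)cc3o2)cc(OC)c1OC
F3 | step 1 | 6,8-dibromo-5,7-dihydroxy-2-(3,4,5-trimethoxyphenyl)-4H-chromen-4-one | COc1cc(-c2cc(=O)c3c(O)c(Br)c(O)c(Br)c3o2)cc(OC)c1OC
F4 | step 2 | 3,5-dibromo-2,6-dimethoxy-4-[3-oxo-3-(3,4,5-trimethoxyphenyl)propanoyl]phenyl 3,4,5-trimethoxybenzoate | COc1cc(C(=O)Oc2c(OC)c(Br)c(C(=O)CC(=O)c3cc(OC)c(OC)c(OC)c3)c(Br)c2OC)cc(OC)c1OC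
F5 | step 3 | 7-hydroxy-5,6,8-trimethoxy-2-(3,4,5-trimethoxyphenyl)-4H-chromen-4-one | COc1cc(-c2cc(=O)c3c(OC)c(OC)c(O)c(OC)c3o2)cc(OC)c1OC
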